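A direct plan would condense two equivalents of the chlorinated dibenzyl acetophenone A1 with the diaryl ether dialdehyde A2 (double Claisen–Schmidt) to the bis-chalcone A3, would rearrange both chalcones with Tl(NO3)3 (trivalent thallium) and close them with acid to the pentabenzyl bis-isoflavone A4, and would finish with BCl3 debenzylation.
Weak point 1, the double oxidative 1,2-aryl shift: stoichiometric toxic thallium would have to rearrange two chalcones in one molecule, free 2'-hydroxychalcones tend to close to aurones or flavanones instead, and two stereocentres would be made only to be erased.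
Weak point 2, the ring chlorination that leads to A1: two ring positions of similar activation compete, and this undirected substitution alone would decide between the 8-chloro and the 6-chloro series, provable only after the fact.
Weak point 3, the protecting-group frame: five benzyl ethers would be put on by partial alkylations of polyphenols that tend to give mixtures, carried through a long linear run to A2 and A3 that builds no ring, and removed at the very end.

**Retrosynthetic overview**
The target is the dehydro-dimer of one 8-chloro-5,7,4'-trihydroxyisoflavone unit: the only bond between the halves is the aryl ether from O4' of one ring B to C3' of the other ring B, ortho to the remaining free 4'-OH.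
Key disconnection: this C3'–O bond, formed last by anodic oxidative coupling of two molecules of the 3',5'-dibromo monomer 5 (zinc work-up); the precursor is half the size of the product and the unsymmetrical linkage needs no differentiation of the halves.
Ring order: ring A is bought with chlorine in place (phenol 3 has a single free hydroxyl, next to chlorine, so O1 can only close there and chlorine must sit at C8); ring C is closed per monomer by one-carbon insertion into a deoxybenzoin (C2–C3 and O1–C2 bonds); the diaryl ether comes last.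
By design there is no thallium aryl shift, no undirected ring chlorination and no benzyl protection; the price is three bromine blocking atoms (one step on, one step off) and four methyl ethers that come with the building block.

Key step: step 3

Assumption: 2-chloro-3,5-dimethoxyphenol (3) is taken as a commercial building block; current density and charge of the electrolysis would be fixed by a short screen.

Step 1
Reactants: 1 (4-hydroxyphenyl)acetic acid
Product: 2 (3,5-dibromo-4-hydroxyphenyl)acetic acid
Conditions: Br2 (2.1 equiv), AcOH, rt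
Reagents that add atoms: bromine, BrBr
Why: Electrophilic aromatic bromination in which the phenol directs both bromine atoms to its two ortho positions (para is occupied), installing the blocking atoms that later steer the oxidative coupling from carbon to oxygen.

Step 2
Reactants: 2 (3,5-dibromo-4-hydroxyphenyl)acetic acid; 3 2-chloro-3,5-dimethoxyphenol
Product: 5 8-chloro-3-(3,5-dibromo-4-hydroxyphenyl)-5,7-dimethoxy-4H-chromen-4-one, via deoxybenzoin 4 (not isolated)
Conditions: BF3·OEt2 (as solvent), 80 °C; then DMF, MsCl, 60 °C; aq. NaOAc work-up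
Reagents that add atoms: N,N-dimethylformamide, CN(C)C=O
Why: One-pot Friedel–Crafts acylation and Vilsmeier-type one-carbon annulation (deoxybenzoin route to isoflavones), in which 2 acylates 3 ortho to its only free hydroxyl under BF2-chelate control to give 4, the activated methylene of 4 is aminomethylenated by the DMF/MsCl iminium salt, and the same hydroxyl, which lies next to chlorine, closes ring C by conjugate addition and loss of dimethylamine, so that chlorine can only end at C8.

Step 3
Reactants: 5 8-chloro-3-(3,5-dibromo-4-hydroxyphenyl)-5,7-dimethoxy-4H-chromen-4-one (two molecules)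
Product: 7 3-{3-bromo-5-[2,6-dibromo-4-(8-chloro-5,7-dimethoxy-4-oxo-4H-chromen-3-yl)phenoxy]-4-hydroxyphenyl}-8-chloro-5,7-dimethoxy-4H-chromen-4-one, via dienone dimer 6 (not isolated)
Conditions: constant-current electrolysis (glassy carbon anode, Pt cathode, undivided cell, low current density, ca. 1.2 F/mol), LiClO4 (0.1 M), MeOH/CH2Cl2, rt; then Zn powder, AcOH, rt
Reagents that add atoms: none
Why: Anodic oxidation of the 2,6-dibromophenol of 5 should give a phenoxyl radical or phenoxonium ion that is attacked by the phenolic oxygen of a second molecule of 5 at a bromine-bearing ortho carbon, giving the 6-aryloxy-2,6-dibromocyclohexa-2,4-dienone 6, and zinc then cleaves the C–Br bond at the sp3 carbon with rearomatisation to the diaryl ether 7. The closest known reaction type is the anodic oxidation of 2,6-dihalo-4-alkylphenols followed by zinc reduction, the electrochemical way to isodityrosine-type ortho-phenoxyphenols. No ring is closed: the step forms the single C3'–O bond that joins two complete isoflavone units, and the unsymmetrical 4'-O-to-3' linkage arises by itself because one molecule reacts through oxygen and the other through carbon. The quaternary carbon of 6 forms as a racemate and is erased by the reduction, so no stereocontrol is needed. The step needs O–C(ortho) coupling in preference to C–C coupling, solvent capture and oxidation of ring A; the two ortho bromines (which disfavour C–C coupling and make the ipso C–O adduct reducible), the blocked para position and the high oxidation potential of the acylated, chlorinated dimethoxy ring A should secure it, and a low current density keeps the concentration of oxidised phenol low.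

Step 4
Reactants: 7 3-{3-bromo-5-[2,6-dibromo-4-(8-chloro-5,7-dimethoxy-4-oxo-4H-chromen-3-yl)phenoxy]-4-hydroxyphenyl}-8-chloro-5,7-dimethoxy-4H-chromen-4-one
Product: 8 8-chloro-3-{4-[5-(8-chloro-5,7-dimethoxy-4-oxo-4H-chromen-3-yl)-2-hydroxyphenoxy]phenyl}-5,7-dimethoxy-4H-chromen-4-one
Conditions: Pd(PPh3)4 (10 mol%), HCO2Na (6 equiv), DMF, 90 °C
Reagents that add atoms: none
Why: Palladium-catalysed transfer hydrogenolysis in which zerovalent palladium with PPh3 inserts into the three C–Br bonds but not into the hindered, electron-rich C8–Cl bonds, formate delivers hydride with loss of CO2, and the homogeneous catalyst should leave the chromone C2=C3 bonds untouched.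

Step 5
Reactants: 8 8-chloro-3-{4-[5-(8-chloro-5,7-dimethoxy-4-oxo-4H-chromen-3-yl)-2-hydroxyphenoxy]phenyl}-5,7-dimethoxy-4H-chromen-4-one
Product: 9 Bisoflavolin M
Conditions: BBr3 (12 equiv), CH2Cl2, −78 °C → rt; MeOH quench, aqueous work-up
Reagents that add atoms: none
Why: Lewis-acid cleavage of aryl methyl ethers in which BBr3 removes the chelated 5-O-methyl groups first and the 7-O-methyl groups on warming, while the diaryl ether and the aryl chlorides are inert, and the absence of hot protic acid avoids ring opening and reclosure (Wessely–Moser) that would move chlorine from C8 to C6.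

**Compound list**
1 | (4-hydroxyphenyl)acetic acid | OC(=O)Cc1ccc(O)cc1 | starting material
2 | (3,5-dibromo-4-hydroxyphenyl)acetic acid | OC(=O)Cc1cc(Br)c(O)c(Br)c1 | intermediate
3 | 2-chloro-3,5-dimethoxyphenol | COc1cc(O)c(Cl)c(OC)c1 | starting material
4 | 1-(3-chloro-2-hydroxy-4,6-dimethoxyphenyl)-2-(3,5-dibromo-4-hydroxyphenyl)ethan-1-one (deoxybenzoin, not isolated) | COc1cc(OC)c(C(=O)Cc2cc(Br)c(O)c(Br)c2)c(O)c1Cl | intermediate
5 | 8-chloro-3-(3,5-dibromo-4-hydroxyphenyl)-5,7-dimethoxy-4H-chromen-4-one | COc1cc(OC)c2c(=O)c(-c3cc(Br)c(O)c(Br)c3)coc2c1Cl | intermediate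
6 | 8-chloro-3-(3,5-dibromo-4-{[1,3-dibromo-5-(8-chloro-5,7-dimethoxy-4-oxo-4H-chromen-3-yl)-2-oxocyclohexa-3,5-dien-1-yl]oxy}phenyl)-5,7-dimethoxy-4H-chromen-4-one (dienone dimer, racemic, not isolated) | O=C1C(Br)=CC(c2coc3c(Cl)c(OC)cc(OC)c3c2=O)=CC1(Br)Oc1c(Br)cc(-c2coc3c(Cl)c(OC)cc(OC)c3c2=O)cc1Br | intermediate
7 | 3-{3-bromo-5-[2,6-dibromo-4-(8-chloro-5,7-dimethoxy-4-oxo-4H-chromen-3-yl)phenoxy]-4-hydroxyphenyl}-8-chloro-5,7-dimethoxy-4H-chromen-4-one | COc1cc(OC)c2c(=O)c(-c3cc(Br)c(O)c(Oc4c(Br)cc(-c5coc6c(Cl)c(OC)cc(OC)c6c5=O)cc4Br)c3)coc2c1Cl | intermediate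
8 | 8-chloro-3-{4-[5-(8-chloro-5,7-dimethoxy-4-oxo-4H-chromen-3-yl)-2-hydroxyphenoxy]phenyl}-5,7-dimethoxy-4H-chromen-4-one | COc1cc(OC)c2c(=O)c(-c3ccc(O)c(Oc4ccc(-c5coc6c(Cl)c(OC)cc(OC)c6c5=O)cc4)c3)coc2c1Cl | intermediate
9 | Bisoflavolin M: 8-chloro-3-{4-[5-(8-chloro-5,7-dihydroxy-4-oxo-4H-chromen-3-yl)-2-hydroxyphenoxy]phenyl}-5,7-dihydroxy-4H-chromen-4-one (achiral) | O=c1c(-c2ccc(Oc3cc(-c4coc5c(Cl)c(O)cc(O)c5c4=O)ccc3O)cc2)coc2c(Cl)c(O)cc(O)c12 | target

Total step count: 5. Longest linear sequence: 5 steps (1 → 2 → 5 → 7 → 8 → 9; building block 3 enters in step 2).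

**Steps most likely to fail**

Step 3 (anodic dimerisation). The oxidised phenol may be captured by methanol at the para carbon or, through conjugation, at C2 of the chromone, may couple through carbon, or may be over-oxidised, so that O–C coupling is not the main path. The fallback is a copper-mediated ether synthesis between two differentiated monomers; it sets out from 5 and 3 and comes back to the route at target 9.
- Exhaustive hydrodebromination of 5 (Pd(PPh3)4, HCO2Na, DMF, 90 °C) would give 8-chloro-3-(4-hydroxyphenyl)-5,7-dimethoxy-4H-chromen-4-one F1.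
- In parallel, 3 and commercial (3-bromo-4-methoxyphenyl)acetic acid would be taken through the one-pot acylation and annulation of step 2. This passes through the deoxybenzoin 2-(3-bromo-4-methoxyphenyl)-1-(3-chloro-2-hydroxy-4,6-dimethoxyphenyl)ethan-1-one F2 (not isolated) and gives 3-(3-bromo-4-methoxyphenyl)-8-chloro-5,7-dimethoxy-4H-chromen-4-one F3.
- Ullmann coupling of the phenol F1 with the aryl bromide F3 (copper iodide CuI, picolinic acid, K3PO4, DMSO, 90 °C; the aryl chlorides should not react) would give the penta-O-methyl ether 8-chloro-3-{4-[5-(8-chloro-5,7-dimethoxy-4-oxo-4H-chromen-3-yl)-2-methoxyphenoxy]phenyl}-5,7-dimethoxy-4H-chromen-4-one F4.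
- BBr3 as in step 5 would cleave all five methyl ethers of F4 to give 9.

Step 4 (selective hydrodebromination). Over-reduction with loss of the C8 chlorines, conjugate reduction of the chromone double bonds by a palladium hydride, or intramolecular C–H arylation of the neighbouring ring to a dibenzofuran may compete. The fallback replaces palladium insertion by a radical chain reduction that discriminates by bond strength: from 7, (Me3Si)3SiH and AIBN in toluene at 80 °C would abstract only bromine atoms, and the high silane concentration would trap the aryl radicals before they cyclise. It comes back to the route at 8 and makes no new compound (F0).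

Step 5 (fourfold demethylation). Cleavage of the non-chelated 7-O-methyl groups may stay incomplete, and forcing with heat and acid may open and reclose the pyranone, moving chlorine from C8 to C6. The fallback splits the deprotection into two mechanistically different stages and sets out from 8. BCl3 (CH2Cl2, 0 °C) would cleave only the two chelated 5-O-methyl groups to give 8-chloro-3-{4-[5-(8-chloro-5-hydroxy-7-methoxy-4-oxo-4H-chromen-3-yl)-2-hydroxyphenoxy]phenyl}-5-hydroxy-7-methoxy-4H-chromen-4-one F5. Nucleophilic SN2 demethylation of the 7-O-methyl groups with NaSEt in DMF at 110 °C, under non-acidic conditions, would then return to the route at 9.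

**Further compounds**
F1 | step 3 | 8-chloro-3-(4-hydroxyphenyl)-5,7-dimethoxy-4H-chromen-4-one | COc1cc(OC)c2c(=O)c(-c3ccc(O)cc3)coc2c1Cl
F2 | step 3 | 2-(3-bromo-4-methoxyphenyl)-1-(3-chloro-2-hydroxy-4,6-dimethoxyphenyl)ethan-1-one | COc1cc(OC)c(C(=O)Cc2ccc(OC)c(Br)c2)c(O)c1Cl
F3 | step 3 | 3-(3-bromo-4-methoxyphenyl)-8-chloro-5,7-dimethoxy-4H-chromen-4-one | COc1cc(OC)c2c(=O)c(-c3ccc(OC)c(Br)c3)coc2c1Cl
F4 | step 3 | 8-chloro-3-{4-[5-(8-chloro-5,7-dimethoxy-4-oxo-4H-chromen-3-yl)-2-methoxyphenoxy]phenyl}-5,7-dimethoxy-4H-chromen-4-one | COc1cc(OC)c2c(=O)c(-c3ccc(OC)c(Oc4ccc(-c5coc6c(Cl)c(OC)cc(OC)c6c5=O)cc4)c3)coc2c1Cl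
F0 | step 4 | none | none
F5 | step 5 | 8-chloro-3-{4-[5-(8-chloro-5-hydroxy-7-methoxy-4-oxo-4H-chromen-3-yl)-2-hydroxyphenoxy]phenyl}-5-hydroxy-7-methoxy-4H-chromen-4-one | COc1cc(O)c2c(=O)c(-c3ccc(O)c(Oc4ccc(-c5coc6c(Cl)c(OC)cc(O)c6c5=O)cc4)c3)coc2c1Cl
A1 | direct plan | 1-[4,6-bis(benzyloxy)-3-chloro-2-hydroxyphenyl]ethan-1-one | CC(=O)c1c(O)c(Cl)c(OCc2ccccc2)cc1OCc1ccccc1
A2 | direct plan | 4-(benzyloxy)-3-(4-formylphenoxy)benzaldehyde | O=Cc1ccc(Oc2cc(C=O)ccc2OCc2ccccc2)cc1
A3 | direct plan | (2E)-1-[4,6-bis(benzyloxy)-3-chloro-2-hydroxyphenyl]-3-{4-[2-(benzyloxy)-5-{(1E)-3-[4,6-bis(benzyloxy)-3-chloro-2-hydroxyphenyl]-3-oxoprop-1-en-1-yl}phenoxy]phenyl}prop-2-en-1-one | O=C(/C=C/c1ccc(Oc2cc(/C=C/C(=O)c3c(O)c(Cl)c(OCc4ccccc4)cc3OCc3ccccc3)ccc2OCc2ccccc2)cc1)c1c(O)c(Cl)c(OCc2ccccc2)cc1OCc1ccccc1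
A4 | direct plan | 5,7-bis(benzyloxy)-3-{4-[2-(benzyloxy)-5-(5,7-bis(benzyloxy)-8-chloro-4-oxo-4H-chromen-3-yl)phenoxy]phenyl}-8-chloro-4H-chromen-4-one | O=c1c(-c2ccc(Oc3cc(-c4coc5c(Cl)c(OCc6ccccc6)cc(OCc6ccccc6)c5c4=O)ccc3OCc3ccccc3)cc2)coc2c(Cl)c(OCc3ccccc3)cc(OCc3ccccc3)c12
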